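**A steady clock.** The ochre run, one of the flasks below, cannot be losing a steady share of its starting material each minute. By 1.8 min the log of charge over what is left stands at 0.0240, or 0.0133 min⁻¹. A steady share would then give 0.113 at 8.5 min, yet the readings give 0.267. That log is the sum of the small shares lost minute by minute, and we call it the fraction-left clock. We read the opening pace as the unaided path and give the surplus of 0.154 to product, which speeds the flask.

| setting | grey | amber | ochre | blue |
|---|---|---|---|---|
| starting material | 0.600 M | 0.360 M | 0.600 M | 0.200 M |
| reagent | 1.80 M | 1.56 M | 0.900 M | 0.900 M |
| free catalyst | 0.00600 M | 0.00600 M | 0.00600 M | 0.00600 M |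
| time |  |  |  | 8.5 min |

| grey run: time / min | grey run: [product] / M | amber run: time / min | amber run: [product] / M | ochre run: time / min | ochre run: [product] / M |
|---|---|---|---|---|---|
| 0.31 | 0.0043 | 0.31 | 0.0017 | 0.31 | 0 |
| 0.92 | 0.0073 | 0.92 | 0.0032 | 0.92 | 0.0056 |
| 1.8 | 0.0235 | 1.8 | 0.0084 | 1.8 | 0.0142 |
| 2.8 | 0.0419 | 2.8 | 0.0170 | 2.8 | 0.0231 |
| 4.0 | 0.0751 | 4.0 | 0.0291 | 4.0 | 0.0469 |
| 5.4 | 0.1356 | 5.4 | 0.0571 | 5.4 | 0.0691 |
| 6.9 | 0.2169 | 6.9 | 0.0768 | 6.9 | 0.1059 |
| 8.5 | 0.3156 | 8.5 | 0.1121 | 8.5 | 0.1407 |

(each reading ± 0.002 M)

- how the opening rate goes with [starting material] round the charge of the grey run: the exponent of the rate at two percent of starting material gone to product (one fixed amount of product, the same in the runs compared)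
- how the opening rate goes with [reagent] round the charge of the grey run: the exponent of the rate at two percent of starting material gone to product
- the amber run starts with 0.240 M less of starting material and of reagent than the grey run, and with no product. Compared where both hold the same amount of starting material, once fifteen percent of what the amber run was charged with has turned into product, is the amber run faster, slower or alike (within a tenth)?
- product in the blue run at 8.5 min, as a share of the starting material charged

- Overall: starting material + reagent -> product, with free catalyst as catalyst.
- Constant volume, constant temperature.
- A reading of a species includes what of it is bound.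
- An order is taken over about fifteen percent of the charge, up and down.

**The floor.** The blue run has the ochre run's reagent and a third of its starting material. We assume the unaided share per minute does not fall with a smaller charge, that is, an order of at most 1. The ochre opening pace alone then gives the blue run 10.7%. That product is 0.152 of the ochre run's at the end, and a larger share earlier, 0.333 at 1.8 min. So at least that end share of the surplus belongs on the blue clock, and the floor rises to 12.8%.

**The ceiling.** Now we assume the unaided amount per minute does not rise with a smaller charge, an order of at least 0. The blue run then makes no more than the ochre run's product, which would be 70.3% of its charge. But the aided path, taken to follow starting material, keeps at most the ochre run's share. Adding the unaided amount to that share lowers the ceiling to 44.8%.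

**Our figure.** The hand stops here; each opening reading carries a scatter of 0.002 M. Splitting the unaided order halfway, at 0.5, and keeping the floor's surplus puts the blue clock at 0.219, which is 19.7%.

**The result.** The forecast, opening with “Product clearly speeds the reaction”, gave orders of 1 and 0.5, the amber run slower, and 13% for the blue run, just above our floor. The simulation gives orders of 0.78 and 0.41, the amber run slower, and 18.6% for the blue run, inside the bracket and 1.1 percentage points below our figure.

    free catalyst + starting material → catalyst-substrate complex (10.86 L mol⁻¹ min⁻¹)
    catalyst-substrate complex + reagent → loaded catalyst (9.720 L mol⁻¹ min⁻¹)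
    loaded catalyst → product + free catalyst (3.642 min⁻¹)
    starting material + reagent + product → 2 product (0.4032 L² mol⁻² min⁻¹)
    2 free catalyst ⇌ resting dimer, settled at all times (469.0 L mol⁻¹)

**What ran.** In the blue run the cycle through catalyst-substrate complex and loaded catalyst ran from the start, with free catalyst in balance with resting dimer, the step taking product joined as product appeared, and the clock stood at 0.206 at 8.5 min. In the amber run the same steps ran while product grew: the clock read 0.288 at a quarter made, at 7.50 min, and 0.693 at half made, at 11.8 min, a pace of 0.0384 min⁻¹ on the first stretch and 0.0954 min⁻¹ on the second.

All runs were generated by integration on assumed constants.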